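**Plan**

1. Retrosynthetic cuts: (a) the pivalate and benzyl protecting groups; (b) the two C–H bonds at C2/C3, back to a C2=C3 enol ether; (c) in one stroke C3–C4 and O1–C8a of the pyran ring; (d) the formyl carbon of the ring B side chain; (e) ring A back to a quinone.
2. Enabling feature: O1–C2–C3 is the O–C=C unit of an arylacetaldehyde enolate (C3 the nucleophilic carbon carrying ring B, O1 the nucleophilic oxygen), and C4 (benzylic) and C8a (ortho ring carbon) of ring A are 1,3-related electrophilic sites. Ring A (O1 para to 6-OH, 7,8-OMe, C4 on C4a) has the substitution pattern of 2,3-dimethoxy-5-methyl-1,4-benzoquinone.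
3. Forward: the quinone gives the ring A 1,3-dielectrophile (benzylic bromide at C4, triflate at C8a, pivalate on O6) in four steps; 2-hydroxy-3,4-dimethoxybenzaldehyde gives the O-benzylated ring B arylacetaldehyde in two steps.
4. The halves are joined and the pyran ring closed in one pot: enolate C-benzylation (C3–C4), then palladium-catalysed enolate O-arylation (O1–C8a) to a 3-aryl-4H-chromene. Rings A and B are preformed; the pyran ring arises last.
5. Stereochemistry: the only centre, C3 (S), is set by iridium-catalysed asymmetric hydrogenation of the helper C2=C3 bond (catalyst control); deprotection ends the route.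

Key step: step 7

Remark: the hydroxyl of hydroquinone 2 next to the ring hydrogen is assumed to be acylated first (steric control). The sense of induction in step 8 is assigned by analogy; the ligand antipode is used if the opposite face is delivered.

**Route**

Step 1
Reactants: 1 2,3-dimethoxy-5-methyl-1,4-benzoquinone
Product: 2 2,3-dimethoxy-5-methylbenzene-1,4-diol
Conditions: Na2S2O4, EtOAc/H2O, rt, under N2
Reagents that add atoms: none
Why: Dithionite reduction of a p-benzoquinone to its hydroquinone is a fast, clean two-phase reaction; no stereocentre is involved.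

Step 2
Reactants: 2 2,3-dimethoxy-5-methylbenzene-1,4-diol
Product: 3 4-hydroxy-2,3-dimethoxy-5-methylphenyl pivalate
Conditions: pivaloyl chloride (1.0 equiv), pyridine, CH2Cl2, −20 to 0 °C
Reagents that add atoms: pivaloyl chloride, CC(C)(C)C(Cl)=O
Why: Sterically controlled mono-acylation of an unsymmetrical hydroquinone: the bulky acid chloride should react at the hydroxyl flanked by a ring hydrogen and leave the hydroxyl flanked by the methyl group (the future C8a oxygen) free.

Step 3
Reactants: 3 4-hydroxy-2,3-dimethoxy-5-methylphenyl pivalate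
Product: 4 2,3-dimethoxy-5-methyl-4-{[(trifluoromethyl)sulfonyl]oxy}phenyl pivalate
Conditions: Tf2O, pyridine, CH2Cl2, 0 °C
Reagents that add atoms: trifluoromethanesulfonic anhydride, O=S(=O)(OS(=O)(=O)C(F)(F)F)C(F)(F)F
Why: Standard phenol triflation turns the oxygen on the future C8a into the leaving group for palladium-catalysed C–O coupling; the pivalate is inert.

Step 4
Reactants: 4 2,3-dimethoxy-5-methyl-4-{[(trifluoromethyl)sulfonyl]oxy}phenyl pivalate
Product: 5 5-(bromomethyl)-2,3-dimethoxy-4-{[(trifluoromethyl)sulfonyl]oxy}phenyl pivalate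
Conditions: NBS, AIBN (cat.), PhCF3, 80 °C
Reagents that add atoms: N-bromosuccinimide, O=C1CCC(=O)N1Br
Why: Wohl–Ziegler radical bromination of the benzylic methyl group (the future C4); the triflate and pivalate withdraw electron density from the ring and so disfavour electrophilic ring bromination.

Step 5
Reactants: 6 2-hydroxy-3,4-dimethoxybenzaldehyde
Product: 7 2-(benzyloxy)-3,4-dimethoxybenzaldehyde
Conditions: BnBr, K2CO3, DMF, 60 °C
Reagents that add atoms: benzyl bromide, BrCc1ccccc1
Why: Williamson etherification protects the 2'-hydroxyl, which would otherwise close onto the acetaldehyde side chain to a benzofuran.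

Step 6
Reactants: 7 2-(benzyloxy)-3,4-dimethoxybenzaldehyde
Product: 9 2-[2-(benzyloxy)-3,4-dimethoxyphenyl]acetaldehyde, via enol ether 8 (not isolated)
Conditions: Ph3P(CH2OMe)Cl, KOtBu, THF, 0 °C to rt; then aq. HCl (2 M), THF, 40 °C; used at once
Reagents that add atoms: (methoxymethyl)triphenylphosphonium chloride, [Cl-].COC[P+](c1ccccc1)(c1ccccc1)c1ccccc1; water, O
Why: Wittig methoxymethylenation followed by acid hydrolysis of the enol ether is the standard one-carbon homologation of an aryl aldehyde to an arylacetaldehyde; the benzyl ether is stable to both stages.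

Step 7
Reactants: 9 2-[2-(benzyloxy)-3,4-dimethoxyphenyl]acetaldehyde; 5 5-(bromomethyl)-2,3-dimethoxy-4-{[(trifluoromethyl)sulfonyl]oxy}phenyl pivalate
Product: 12 3-[2-(benzyloxy)-3,4-dimethoxyphenyl]-7,8-dimethoxy-4H-chromen-6-yl pivalate, via potassium enolate 10 (not isolated), via racemic aldehyde 11 (not isolated)
Conditions: KN(SiMe3)2 (1.0 equiv), toluene, −78 °C (9 added to the base); then 5, −78 °C to rt; then K3PO4, Pd2(dba)3 (cat.), DPEphos (cat.), 100 °C
Reagents that add atoms: none
Why: Proposed new method: KN(SiMe3)2 converts 9 completely into the aryl-conjugated potassium enolate 10, so no free aldehyde is left for aldol addition; its soft α-carbon C3 displaces the benzylic bromide of 5 (SN2) to form C3–C4 in racemic aldehyde 11, then K3PO4 re-enolises 11 (its one α-H is activated by ring B and the formyl group), zerovalent palladium inserts into the C8a–OTf bond, and C–O reductive elimination transfers the enolate oxygen O1 to C8a. The closest known reaction types are the copper-catalysed domino C-benzylation/O-arylation of β-keto esters with 2-bromobenzyl bromides to 4H-chromenes and the palladium-catalysed intramolecular O-arylation of ketone enolates to benzofurans; new here are the simple aldehyde enolate and the aryl triflate. The pyran ring closes by O-arylation through a seven-membered aryl(enolato)palladium chelate, formally a 6-exo closure onto C8a, and C-arylation is excluded because it would give a four-membered ring. No stereocentre is created for the target: C3 of 11 is racemic and becomes sp2 in 12, so control is deferred to step 8. The step needs C- over O-benzylation (soft bromide, potassium enolate in toluene), reaction at the benzylic bromide before the triflate (the hindered triflate reacts only with palladium at 100 °C), and O-arylation over formyl C–H acylation to an indanone (favoured by the acidity of the α-H and the phosphate base).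

Step 8
Reactants: 12 3-[2-(benzyloxy)-3,4-dimethoxyphenyl]-7,8-dimethoxy-4H-chromen-6-yl pivalate
Product: 13 (3S)-3-[2-(benzyloxy)-3,4-dimethoxyphenyl]-7,8-dimethoxy-3,4-dihydro-2H-chromen-6-yl pivalate
Conditions: [Ir(cod)((S)-tBu-PHOX)][B(C6H3(CF3)2)4] (2 mol%), H2 (50 bar), CH2Cl2, rt
Reagents that add atoms: none
Why: Iridium N,P-ligand catalysts hydrogenate trisubstituted aryl alkenes and cyclic enol ethers, 4H-chromenes included, with high enantioselectivity (iridium-catalysed asymmetric hydrogenation); H2 is delivered to one face of the C2=C3 bond under catalyst control, which sets C3 as S.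

Step 9
Reactants: 13 (3S)-3-[2-(benzyloxy)-3,4-dimethoxyphenyl]-7,8-dimethoxy-3,4-dihydro-2H-chromen-6-yl pivalate
Product: 15 (3S)-3-(2-hydroxy-3,4-dimethoxyphenyl)-7,8-dimethoxy-3,4-dihydro-2H-chromen-6-ol, via phenol pivalate 14 (not isolated)
Conditions: H2 (1 atm), Pd/C, MeOH–EtOAc, rt; then K2CO3 (cat.), MeOH, 40 °C, kept under H2; aq. NH4Cl work-up
Reagents that add atoms: none
Why: Hydrogenolysis removes the benzyl ether and base-catalysed transesterification removes the aryl pivalate; C3 is neither acidic nor attached to a cleavable bond, so its configuration is untouched.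

**Compound list**

1 | 2,3-dimethoxy-5-methyl-1,4-benzoquinone | COC1=C(OC)C(=O)C(C)=CC1=O | starting material
2 | 2,3-dimethoxy-5-methylbenzene-1,4-diol | COc1c(O)cc(C)c(O)c1OC | intermediate
3 | 4-hydroxy-2,3-dimethoxy-5-methylphenyl pivalate | COc1c(OC(=O)C(C)(C)C)cc(C)c(O)c1OC | intermediate
4 | 2,3-dimethoxy-5-methyl-4-{[(trifluoromethyl)sulfonyl]oxy}phenyl pivalate | COc1c(OC(=O)C(C)(C)C)cc(C)c(OS(=O)(=O)C(F)(F)F)c1OC | intermediate
5 | 5-(bromomethyl)-2,3-dimethoxy-4-{[(trifluoromethyl)sulfonyl]oxy}phenyl pivalate | COc1c(OC(=O)C(C)(C)C)cc(CBr)c(OS(=O)(=O)C(F)(F)F)c1OC | intermediate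
6 | 2-hydroxy-3,4-dimethoxybenzaldehyde | COc1ccc(C=O)c(O)c1OC | starting material
7 | 2-(benzyloxy)-3,4-dimethoxybenzaldehyde | COc1ccc(C=O)c(OCc2ccccc2)c1OC | intermediate
8 | 2-(benzyloxy)-3,4-dimethoxy-1-(2-methoxyethenyl)benzene (E/Z mixture) | COC=Cc1ccc(OC)c(OC)c1OCc1ccccc1 | intermediate
9 | 2-[2-(benzyloxy)-3,4-dimethoxyphenyl]acetaldehyde | O=CCc1ccc(OC)c(OC)c1OCc1ccccc1 | intermediate
10 | potassium 2-[2-(benzyloxy)-3,4-dimethoxyphenyl]ethenolate | [K+].[O-]C=Cc1ccc(OC)c(OC)c1OCc1ccccc1 | intermediate
11 | 5-{2-[2-(benzyloxy)-3,4-dimethoxyphenyl]-3-oxopropyl}-2,3-dimethoxy-4-{[(trifluoromethyl)sulfonyl]oxy}phenyl pivalate (racemic) | O=CC(Cc1cc(OC(=O)C(C)(C)C)c(OC)c(OC)c1OS(=O)(=O)C(F)(F)F)c1ccc(OC)c(OC)c1OCc1ccccc1 | intermediate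
12 | 3-[2-(benzyloxy)-3,4-dimethoxyphenyl]-7,8-dimethoxy-4H-chromen-6-yl pivalate | COc1ccc(C2=COc3c(cc(OC(=O)C(C)(C)C)c(OC)c3OC)C2)c(OCc2ccccc2)c1OC | intermediate
13 | (3S)-3-[2-(benzyloxy)-3,4-dimethoxyphenyl]-7,8-dimethoxy-3,4-dihydro-2H-chromen-6-yl pivalate | COc1ccc([C@H]2COc3c(cc(OC(=O)C(C)(C)C)c(OC)c3OC)C2)c(OCc2ccccc2)c1OC | intermediate
14 | (3S)-3-(2-hydroxy-3,4-dimethoxyphenyl)-7,8-dimethoxy-3,4-dihydro-2H-chromen-6-yl pivalate | COc1ccc([C@H]2COc3c(cc(OC(=O)C(C)(C)C)c(OC)c3OC)C2)c(O)c1OC | intermediate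
15 | (3S)-3-(2-hydroxy-3,4-dimethoxyphenyl)-7,8-dimethoxy-3,4-dihydro-2H-chromen-6-ol | COc1ccc([C@H]2COc3c(cc(O)c(OC)c3OC)C2)c(O)c1OC | target

**Summary**

Total step count: 9. Longest linear sequence: 7 steps (steps 1, 2, 3, 4, 7, 8, 9).

**Steps most likely to fail**

Step 7 (Proposed new method). What may go wrong: loss of the enolate to aldol addition or to proton exchange with 11 (over-alkylation), O-benzylation, slow oxidative addition at the hindered electron-rich triflate, or diversion of the arylpalladium species to formyl C–H acylation. Fallback with known chemistry, from 9 and 5 back to 13: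
- Aldehyde 9 is oxidised (NaClO2, NaH2PO4, 2-methyl-2-butene, t-BuOH/H2O; Pinnick oxidation) to 2-[2-(benzyloxy)-3,4-dimethoxyphenyl]acetic acid F1.
- F1 is coupled through its pivaloyl mixed anhydride (pivaloyl chloride, Et3N, LiCl, THF) with (S)-4-benzyl-2-oxazolidinone to the N-acyl oxazolidinone F2.
- Evans alkylation of the sodium enolate of F2 (NaN(SiMe3)2, THF, −78 °C) with bromide 5 should give the (S)-configured alkylated imide F3. The electrophile approaches the chelated Z-enolate on the face away from the auxiliary benzyl group.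
- Reductive removal of the auxiliary (NaBH4, THF/H2O, 0 °C to rt) gives the (S)-primary alcohol F4.
- Palladium-catalysed intramolecular etherification of the aryl triflate (Pd(OAc)2, 2-(di-tert-butylphosphino)-1,1'-binaphthyl, K3PO4, toluene, 80 °C) closes the pyran ring to 13. Compound 12 and step 8 are bypassed.

Step 8. What may go wrong: poor facial discrimination on a 2-unsubstituted 3-aryl enol ether, and hydration or double-bond migration of the acid-sensitive enol ether under the cationic iridium hydride. Fallback from 12 back to 14: heterogeneous hydrogenation (H2, Pd/C, MeOH–EtOAc) reduces the enol ether and cleaves the benzyl ether to the racemic phenol pivalate F5. The enantiomers are separated by preparative chromatography on a chiral stationary phase. The (S)-enantiomer is compound 14 and continues with the methanolysis stage of step 9.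

Step 4. What may go wrong: electrophilic bromination at the free ring position (para to a methoxy group) and over-bromination to the dibromomethyl compound. Fallback from 6 back to 5, which brings in the benzylic carbon as a formyl group and avoids radical bromination:
- Elbs persulfate oxidation of 6 (K2S2O8, aq. NaOH, 0 °C to rt) hydroxylates para to the phenol and gives potassium 5-formyl-4-hydroxy-2,3-dimethoxyphenyl sulfate F6.
- F6 is hydrolysed in the same pot (aq. HCl, 80 °C) to 2,5-dihydroxy-3,4-dimethoxybenzaldehyde F7.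
- The 5-hydroxyl, which unlike the 2-hydroxyl is not hydrogen-bonded to the formyl group, is pivaloylated selectively (pivaloyl chloride, pyridine, CH2Cl2, 0 °C) to 5-formyl-4-hydroxy-2,3-dimethoxyphenyl pivalate F8.
- Triflation (Tf2O, pyridine, CH2Cl2, 0 °C) gives 5-formyl-2,3-dimethoxy-4-{[(trifluoromethyl)sulfonyl]oxy}phenyl pivalate F9.
- NaBH4 (MeOH/THF, 0 °C) reduces the aldehyde to 5-(hydroxymethyl)-2,3-dimethoxy-4-{[(trifluoromethyl)sulfonyl]oxy}phenyl pivalate F10.
- PBr3 (CH2Cl2, 0 °C) converts F10 into bromide 5.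

**Further compounds**

F1 | step 7 | 2-[2-(benzyloxy)-3,4-dimethoxyphenyl]acetic acid | OC(=O)Cc1ccc(OC)c(OC)c1OCc1ccccc1
F2 | step 7 | (4S)-4-benzyl-3-{2-[2-(benzyloxy)-3,4-dimethoxyphenyl]acetyl}-1,3-oxazolidin-2-one | O=C(Cc1ccc(OC)c(OC)c1OCc1ccccc1)N1[C@@H](Cc2ccccc2)COC1=O
F3 | step 7 | 5-{(2S)-3-[(4S)-4-benzyl-2-oxo-1,3-oxazolidin-3-yl]-2-[2-(benzyloxy)-3,4-dimethoxyphenyl]-3-oxopropyl}-2,3-dimethoxy-4-{[(trifluoromethyl)sulfonyl]oxy}phenyl pivalate | O=C([C@@H](Cc1cc(OC(=O)C(C)(C)C)c(OC)c(OC)c1OS(=O)(=O)C(F)(F)F)c1ccc(OC)c(OC)c1OCc1ccccc1)N1[C@@H](Cc2ccccc2)COC1=O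
F4 | step 7 | 5-{(2S)-2-[2-(benzyloxy)-3,4-dimethoxyphenyl]-3-hydroxypropyl}-2,3-dimethoxy-4-{[(trifluoromethyl)sulfonyl]oxy}phenyl pivalate | OC[C@@H](Cc1cc(OC(=O)C(C)(C)C)c(OC)c(OC)c1OS(=O)(=O)C(F)(F)F)c1ccc(OC)c(OC)c1OCc1ccccc1
F5 | step 8 | 3-(2-hydroxy-3,4-dimethoxyphenyl)-7,8-dimethoxy-3,4-dihydro-2H-chromen-6-yl pivalate (racemic) | COc1ccc(C2COc3c(cc(OC(=O)C(C)(C)C)c(OC)c3OC)C2)c(O)c1OC
F6 | step 4 | potassium 5-formyl-4-hydroxy-2,3-dimethoxyphenyl sulfate | [K+].COc1c(OS(=O)(=O)[O-])cc(C=O)c(O)c1OC
F7 | step 4 | 2,5-dihydroxy-3,4-dimethoxybenzaldehyde | COc1c(O)cc(C=O)c(O)c1OC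
F8 | step 4 | 5-formyl-4-hydroxy-2,3-dimethoxyphenyl pivalate | COc1c(OC(=O)C(C)(C)C)cc(C=O)c(O)c1OC
F9 | step 4 | 5-formyl-2,3-dimethoxy-4-{[(trifluoromethyl)sulfonyl]oxy}phenyl pivalate | COc1c(OC(=O)C(C)(C)C)cc(C=O)c(OS(=O)(=O)C(F)(F)F)c1OC
F10 | step 4 | 5-(hydroxymethyl)-2,3-dimethoxy-4-{[(trifluoromethyl)sulfonyl]oxy}phenyl pivalate | COc1c(OC(=O)C(C)(C)C)cc(CO)c(OS(=O)(=O)C(F)(F)F)c1OC
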